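**Remark on the chemistry (assumption):** the transfer hydrogenation of ynone 5 is taken to follow the usual model, with the alkynyl group in the place of the aryl group of an aryl ketone. The Marshall reaction is taken to run by anti SN2′ palladation and syn SE2′ addition. The descriptors of 6, 7, 10 and 11 rest on this.

## Analysis of the target

Gnetucleistol F (26) is a 2-aryl-3-hydroxymethyl-2,3-dihydrobenzofuran. A benzo ring (C3a, C4 to C7, C7a) is fused to a dihydrofuran ring (O1, C2, C3). C2 carries a 4-hydroxy-3,5-dimethoxyphenyl (syringyl) ring, C7 a methoxy group and C5 an (E)-3,5-dihydroxystyryl group. The only stereocentres are the adjacent C2 (R, a benzylic ether carbon) and C3 (S). Aryl and hydroxymethyl are trans, which in an open chain Ar–CH(O)–CH(CH2O)–C corresponds to the anti arrangement. Sensitive features are the electron-rich stilbene with its resorcinol ring (acid, oxidants, hydrogenation) and the C2–O1 benzylic ether para to a free phenol (ionisation or quinone-methide formation, hence ring opening and epimerisation). The hard part is the benzo ring, a 1,2,3,5-tetrasubstituted benzene with four different substituents that must be built with full regiocontrol next to two stereocentres of defined absolute configuration. The strategy rests on the fact that C3a and C7a are spanned by the three-atom chain O1–C2–C3. If the benzene ring is cut into three two-carbon units, C7a–C7 and C3a–C4 are alkynes held at the two ends of that chain and C5–C6 is a free alkyne, so one cyclotrimerisation of a chiral 1,6-diyne makes both fused rings at once.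

## Retrosynthetic reasoning

**26 to 25.** The last step only frees hydroxyl groups: the four benzyl–oxygen bonds of 25 are cut. One kind of protecting group on all four oxygens allows a single operation. The cleavage has to be a Lewis-acid one, because hydrogenolysis would reduce the alkene.

**25 to 21 and 23.** The stilbene C=C bond is cut, to aldehyde 21 and benzylic phosphonate 23 (one step from bromide 22). This is the most convergent cut, it keeps the resorcinol ring away from the chiral half until late, and the forward olefination is reliably E-selective. It also fixes what the ring construction must deliver at C5: a formyl group, carried as an acetal.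

**21 to 20, 19 and 18.** The aldehyde comes from acetal 20. The C7–O bond is traced back through a C7–I bond (19) to a C7–Si bond (18). An oxygen substituent cannot sit on the terminus of an ynol ether, so silicon holds the place during ring construction and also serves there as the bulky orienting group. The acetal is kept until the methoxy group is in, so that no aldehyde meets alkoxide at elevated temperature.

**18 to 16 and 17.** This is the key disconnection. The bonds C3a–C7a, C4–C5 and C6–C7 are cut, which opens the benzene ring and the dihydrofuran ring together. What remains is diyne 16, with both stereocentres on its tether, and the acetal alkyne 17. No other cut removes two rings and leaves the stereocentres in an open chain, where they are easy to set. The forward reaction must join three alkynes in one orientation, at a temperature the benzylic ynol ether survives.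

**16 to 15, 11 and 12.** The carbon-bound alkyne of 16 is unmasked from its trimethylsilyl derivative 15. The O–C(sp) bond of the ynol ether is cut to alcohol 11 and trichloroethylene 12, which supplies C7a and C7. The two alkyne termini need caps of different lability, trimethylsilyl on carbon and triethylsilyl on the ynol ether. The primary oxygen is a benzyl ether and not a silyl ether: alkoxide formation at the neighbouring carbinol would invite a 1,5-silyl shift between the two oxygens, and a silyl ether would be at risk in the later methoxylation.

**11 to 7 and 9.** The C2–C3 bond is cut between aldehyde 9 and the propargylic carbon of mesylate 7. One carbon–carbon bond formation then sets both stereocentres: the propargylic centre from the mesylate, the carbinol centre from a cyclic transition state that gives the anti isomer. No other cut sets both at once from a single small chiral reagent.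

**7 to 1 and 3; 9 to 8.** Mesylate 7 comes from alcohol 6, which is made by asymmetric reduction of ynone 5. The ynone is assembled from Weinreb amide 2 (from acid chloride 1) and alkyne 3. Aldehyde 9 is the benzyl ether of syringaldehyde 8.

## Alternatives that were turned down

**Alternative 1:** The C3–C3a bond is disconnected, and the five-membered ring is traced back to the six-membered ring of an enantiopure flavanone that already holds the brominated, methoxylated benzo ring. In the forward step a trivalent-iodine oxidant in acidic orthoformate attacks the enol ether at C3. The benzo-ring carbon migrates from the carbonyl carbon to C3, and the former carbonyl carbon ends as the ester of methyl trans-5-bromo-2-(3,5-dimethoxy-4-mesyloxyphenyl)-7-methoxy-2,3-dihydrobenzofuran-3-carboxylate A1.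
- For it: the substitution pattern of the benzo ring is bought, not made, so there is no regiochemical question. The trans relationship follows from the shift. The sequence is shorter than the chosen one. On these points it is the stronger plan.
- Against it: the C2 stereocentre of a flavanone is a benzylic ether β to a ketone and can racemise by ring opening to the chalcone under the acidic conditions of the shift. The syringyl ring must be deactivated as a sulfonate so that it is neither oxidised nor migrates. The ester has to be reduced and the bromide turned into the styryl group afterwards.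
- In comparison, the chosen route makes both stereocentres in one reagent-controlled step and never passes them through a retro-Michael manifold. It also delivers C5 at the aldehyde oxidation level.

**Alternative 2:** Four bonds of the benzo ring are disconnected (C3a–C4, C4–C5, C6–C7, C7–C7a), back to a chiral dihydrofuranyl diazoketone and a silyloxyalkyne. In the forward step, irradiation triggers a Wolff shift to a vinylketene. The ketene adds the alkyne in a (2+2) sense, the cyclobutenone opens and the dienylketene closes, giving trans-2-(4-benzyloxy-3,5-dimethoxyphenyl)-3-(benzyloxymethyl)-5-(triisopropylsilyloxy)-2,3-dihydrobenzofuran-7-ol A2.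
- For it: the regiochemistry is fixed by the mechanism and needs no steric steering. The C7 oxygen arrives as a free phenol that can be methylated at once, which is better than the silicon–iodine–oxygen detour of the chosen route.
- Against it: C5 arrives as an oxygen where the target needs a carbon, so desilylation, sulfonylation and a cross-coupling follow. The precursor is an acid-labile enol ether that already carries both stereocentres and a diazoketone, and it takes many steps to reach.
- In comparison, the chosen route reaches its precursor in few steps from an aldehyde and puts a carbon at C5 directly.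

**Alternative 3:** The C2–C3 and O1–C2 bonds are disconnected, back to an ortho-quinone methide and a chiral benzylic sulfonium ylide of the syringyl type. In the forward step, base releases the quinone methide from a sulfonyl phenol. The ylide adds to its exocyclic carbon and the phenoxide displaces the sulfide, giving trans-2-(4-benzyloxy-3,5-dimethoxyphenyl)-5-bromo-3-[(tert-butyldimethylsilyloxy)methyl]-7-methoxy-2,3-dihydrobenzofuran A3.
- For it: this is the most convergent and probably the shortest plan. The arene is bought and the trans ring follows from the reversible betaine. In step economy it is stronger than the chosen route.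
- Against it: the absolute configuration depends on a stoichiometric chiral sulfide attached to a very electron-rich benzylic position that ionises easily, so the enantioselectivity is uncertain. The quinone methide carries a CH2O-silyl group with adjacent C–H bonds and can tautomerise to a vinylphenol or lose silanolate. The bromide still has to become the styryl group.
- In comparison, the chosen route takes its absolute configuration from a catalytic asymmetric reduction relayed by a stereospecific reagent and does not depend on facial selectivity at a planar intermediate.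

Key step: step 9

## Route

Step 1
Reactants: 1 benzyloxyacetyl chloride
Product: 2 2-(benzyloxy)-N-methoxy-N-methylacetamide
Conditions: MeNH(OMe)·HCl, pyridine, CH2Cl2, 0 °C → rt
Reagents that add atoms: N,O-dimethylhydroxylamine hydrochloride, CNOC.Cl
Why: Acylation of the hydroxylamine by the acid chloride (Weinreb amide formation); pyridine, not a stronger amine, avoids ketene formation from the α-alkoxy acid chloride.

Step 2
Reactants: 2 2-(benzyloxy)-N-methoxy-N-methylacetamide; 3 ethynyltrimethylsilane
Product: 5 1-(benzyloxy)-4-(trimethylsilyl)but-3-yn-2-one, via lithium (trimethylsilyl)acetylide 4 (not isolated)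
Conditions: 3, n-BuLi, THF, −78 °C; then 2, −78 → −20 °C; cold aq. NH4Cl
Reagents that add atoms: none
Why: Weinreb ketone synthesis: the chelated tetrahedral adduct stops at single addition and releases the ynone only on quench, and the cold quench keeps the liberated hydroxylamine from adding to the ynone.

Step 3
Reactants: 5 1-(benzyloxy)-4-(trimethylsilyl)but-3-yn-2-one
Product: 6 (R)-1-(benzyloxy)-4-(trimethylsilyl)but-3-yn-2-ol
Conditions: Ru[(S,S)-TsDPEN](p-cymene) (2 mol %), i-PrOH, rt
Reagents that add atoms: none
Why: Noyori asymmetric transfer hydrogenation of an alkynyl ketone, a substrate class that is reduced with high enantioselectivity; the (S,S)-ligand sets the new stereocentre with the alkynyl group in the place of the aryl group of the usual model, which is the (R)-carbinol here because CH2OBn outranks the alkynyl carbon.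

Step 4
Reactants: 6 (R)-1-(benzyloxy)-4-(trimethylsilyl)but-3-yn-2-ol
Product: 7 (R)-1-(benzyloxy)-4-(trimethylsilyl)but-3-yn-2-yl methanesulfonate
Conditions: MsCl, Et3N, CH2Cl2, −78 → −20 °C; used without chromatography
Reagents that add atoms: methanesulfonyl chloride, CS(=O)(=O)Cl
Why: O-Sulfonylation with retention at carbon; the propargylic mesylate is kept cold and used directly because it ionises easily.

Step 5
Reactants: 8 syringaldehyde
Product: 9 4-(benzyloxy)-3,5-dimethoxybenzaldehyde
Conditions: BnBr, K2CO3, DMF, 60 °C
Reagents that add atoms: benzyl bromide, BrCc1ccccc1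
Why: Williamson etherification of the phenoxide; the benzyl ether withstands the organometallic, basic and mildly acidic steps that follow.

Step 6
Reactants: 7 (R)-1-(benzyloxy)-4-(trimethylsilyl)but-3-yn-2-yl methanesulfonate; 9 4-(benzyloxy)-3,5-dimethoxybenzaldehyde
Product: 11 (1R,2S)-1-[4-(benzyloxy)-3,5-dimethoxyphenyl]-2-[(benzyloxy)methyl]-4-(trimethylsilyl)but-3-yn-1-ol, via allenylzinc reagent 10 (not isolated)
Conditions: Pd(OAc)2 (5 mol %), PPh3 (5 mol %), Et2Zn (3 equiv), THF, −78 → −20 °C; aq. NH4Cl
Reagents that add atoms: none
Why: Marshall propargylation: zerovalent palladium displaces the mesylate in anti SN2′ fashion, transmetalation gives the configurationally defined allenylzinc 10, and this adds to 9 through a cyclic syn SE2′ transition state. The propargylic centre (later C3) is set with net inversion by the mesylate; the carbinol centre (later C2) is set by the cyclic transition state, in which the aryl group avoids the CH2OBn group, so the anti isomer should predominate and the minor syn isomer would be removed by chromatography.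

Step 7
Reactants: 11 (1R,2S)-1-[4-(benzyloxy)-3,5-dimethoxyphenyl]-2-[(benzyloxy)methyl]-4-(trimethylsilyl)but-3-yn-1-ol; 12 trichloroethylene
Product: 15 triethyl({[(1R,2S)-1-[4-(benzyloxy)-3,5-dimethoxyphenyl]-2-[(benzyloxy)methyl]-4-(trimethylsilyl)but-3-yn-1-yl]oxy}ethynyl)silane, via (E)-1,2-dichlorovinyl ether 13 (not isolated), via lithium alkynyl ether 14 (not isolated)
Conditions: KH, THF, 0 °C → rt; 12, −50 °C → rt; then n-BuLi (2.5 equiv), −78 → −40 °C; Et3SiCl, −78 → 0 °C; chromatography on Et3N-deactivated silica
Reagents that add atoms: chlorotriethylsilane, CC[Si](Cl)(CC)CC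
Why: Trichloroethylene route to ynol ethers: the potassium alkoxide adds to dichloroacetylene formed in the flask from 12, giving 13; two equivalents of butyllithium then effect elimination and chlorine–lithium exchange to 14, which is silylated on carbon. The carbinol carbon is not touched and keeps its configuration, and the benzyl ether on the primary oxygen cannot migrate to the alkoxide as a silyl ether could.

Step 8
Reactants: 15 triethyl({[(1R,2S)-1-[4-(benzyloxy)-3,5-dimethoxyphenyl]-2-[(benzyloxy)methyl]-4-(trimethylsilyl)but-3-yn-1-yl]oxy}ethynyl)silane
Product: 16 triethyl({[(1R,2S)-1-[4-(benzyloxy)-3,5-dimethoxyphenyl]-2-[(benzyloxy)methyl]but-3-yn-1-yl]oxy}ethynyl)silane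
Conditions: K2CO3 (0.3 equiv), MeOH/THF (1:1), 0 °C, monitored and stopped at full conversion of 15
Reagents that add atoms: none
Why: Base-catalysed methanolysis of an alkynyl C–Si bond is much faster for the unhindered trimethylsilyl group than for the triethylsilyl group, so the carbon-bound alkyne should be freed while the silyl ynol ether is kept (selective protodesilylation of an alkynylsilane). The ynol ether is stable to base; low temperature guards against its thermal rearrangement.

Step 9
Reactants: 16 triethyl({[(1R,2S)-1-[4-(benzyloxy)-3,5-dimethoxyphenyl]-2-[(benzyloxy)methyl]but-3-yn-1-yl]oxy}ethynyl)silane; 17 3,3-diethoxyprop-1-yne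
Product: 18 (2R,3S)-2-[4-(benzyloxy)-3,5-dimethoxyphenyl]-3-[(benzyloxy)methyl]-5-(diethoxymethyl)-7-(triethylsilyl)-2,3-dihydrobenzofuran
Conditions: [Rh(cod)2]BF4 (5 mol %), rac-BINAP (5 mol %), CH2Cl2, H2 then Ar; 17 (3 equiv); slow addition of 16, rt
Reagents that add atoms: none
Why: Hydrogenation of the cyclooctadiene ligands leaves a cationic monovalent rhodium–BINAP fragment that binds both alkynes of 16 and couples their tether-side carbons oxidatively to a trivalent rhodacyclopentadiene; this forms C3a–C7a and closes the dihydrofuran ring (oxidative cyclisation of a 1,6-diyne, each alkyne closing in exo fashion across the three-atom O1–C2–C3 tether). Alkyne 17 then inserts into the unhindered Rh–C4 bond, and reductive elimination from the rhodacycloheptatriene forms C4–C5 and C6–C7, closes the benzene ring and returns monovalent rhodium. The closest known reaction type is the cationic rhodium–bisphosphine (2+2+2) cycloaddition of heteroatom-tethered 1,6-diynes with monoalkynes, established for ynamide-tethered diynes (indolines, carbazoles) and for aryl alkynyl ether diynes (dibenzofurans); silyl ynol ethers are also known partners in metal-mediated cyclotrimerisation. No stereocentre is formed: C2 and C3 lie on the tether, take no part in any bond change, and their anti relationship becomes the trans relationship of the ring. The step needs regioselectivity in the insertion of 17 and chemoselectivity for cross- over homo-trimerisation. The first rests on the triethylsilyl group at the ynol-ether terminus, which shields the Rh–C7 bond and disfavours the orientation that would put the acetal-bearing carbon next to it, so that this carbon should bond to C4 (becoming C5) and the CH terminus to C7 (becoming C6); the second rests on slow addition of 16 to an excess of 17. Room temperature and a non-acidic medium keep the benzylic silyl ynol ether below the range of retro-ene loss of a silylketene and of sigmatropic rearrangement.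

Step 10
Reactants: 18 (2R,3S)-2-[4-(benzyloxy)-3,5-dimethoxyphenyl]-3-[(benzyloxy)methyl]-5-(diethoxymethyl)-7-(triethylsilyl)-2,3-dihydrobenzofuran
Product: 19 (2R,3S)-2-[4-(benzyloxy)-3,5-dimethoxyphenyl]-3-[(benzyloxy)methyl]-5-(diethoxymethyl)-7-iodo-2,3-dihydrobenzofuran
Conditions: ICl (1.05 equiv), 2,6-di-tert-butylpyridine, CH2Cl2, −78 → −20 °C; aq. Na2S2O3
Reagents that add atoms: iodine monochloride, ClI
Why: Electrophilic ipso-iododesilylation: attack at C7 is favoured by the ortho ring oxygen and by β-silicon stabilisation of the arenium ion, which should make it much faster than C–H iodination of the syringyl ring, whose free positions are flanked on both sides. The hindered base takes up acid so that the diethyl acetal survives.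

Step 11
Reactants: 19 (2R,3S)-2-[4-(benzyloxy)-3,5-dimethoxyphenyl]-3-[(benzyloxy)methyl]-5-(diethoxymethyl)-7-iodo-2,3-dihydrobenzofuran
Product: 20 (2R,3S)-2-[4-(benzyloxy)-3,5-dimethoxyphenyl]-3-[(benzyloxy)methyl]-5-(diethoxymethyl)-7-methoxy-2,3-dihydrobenzofuran
Conditions: CuI (10 mol %), 3,4,7,8-tetramethyl-1,10-phenanthroline (20 mol %), Cs2CO3, MeOH/toluene, 90 °C, sealed tube
Reagents that add atoms: methanol, CO
Why: Ligand-accelerated Ullmann-type C–O coupling of an aryl iodide with methanol; the acetal and the benzyl ethers are inert to carbonate base, and no silyl ether is present that methoxide could cleave.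

Step 12
Reactants: 20 (2R,3S)-2-[4-(benzyloxy)-3,5-dimethoxyphenyl]-3-[(benzyloxy)methyl]-5-(diethoxymethyl)-7-methoxy-2,3-dihydrobenzofuran
Product: 21 (2R,3S)-2-[4-(benzyloxy)-3,5-dimethoxyphenyl]-3-[(benzyloxy)methyl]-7-methoxy-2,3-dihydrobenzofuran-5-carbaldehyde
Conditions: PPTS (cat.), acetone/H2O (9:1), rt
Reagents that add atoms: water, O
Why: Acid-catalysed hydrolysis of an aryl diethyl acetal, which is far more labile than the benzyl ethers or the benzylic ring ether under this weak acid.

Step 13
Reactants: 22 3,5-bis(benzyloxy)benzyl bromide
Product: 23 diethyl [3,5-bis(benzyloxy)benzyl]phosphonate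
Conditions: P(OEt)3 (neat), 130 °C
Reagents that add atoms: triethyl phosphite, CCOP(OCC)OCC
Why: Michaelis–Arbuzov reaction of a reactive benzylic bromide; bromoethane distils off and drives the reaction.

Step 14
Reactants: 21 (2R,3S)-2-[4-(benzyloxy)-3,5-dimethoxyphenyl]-3-[(benzyloxy)methyl]-7-methoxy-2,3-dihydrobenzofuran-5-carbaldehyde; 23 diethyl [3,5-bis(benzyloxy)benzyl]phosphonate
Product: 25 (2R,3S)-2-[4-(benzyloxy)-3,5-dimethoxyphenyl]-3-[(benzyloxy)methyl]-5-{(E)-2-[3,5-bis(benzyloxy)phenyl]ethenyl}-7-methoxy-2,3-dihydrobenzofuran, via potassium phosphonate carbanion 24 (not isolated)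
Conditions: 23 (1.3 equiv), KOtBu (1.25 equiv), THF, 0 °C; then 21, 0 °C → rt
Reagents that add atoms: none
Why: Horner–Wadsworth–Emmons olefination with a semi-stabilised benzylphosphonate anion, which gives the (E)-stilbene through the more stable anti oxaphosphetane. The anion is formed before the aldehyde is added, so no free alkoxide base meets the dihydrobenzofuran and neither stereocentre is touched.

Step 15
Reactants: 25 (2R,3S)-2-[4-(benzyloxy)-3,5-dimethoxyphenyl]-3-[(benzyloxy)methyl]-5-{(E)-2-[3,5-bis(benzyloxy)phenyl]ethenyl}-7-methoxy-2,3-dihydrobenzofuran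
Product: 26 Gnetucleistol F, 5-{(E)-2-[(2R,3S)-2-(4-hydroxy-3,5-dimethoxyphenyl)-3-(hydroxymethyl)-7-methoxy-2,3-dihydrobenzofuran-5-yl]ethenyl}benzene-1,3-diol
Conditions: BCl3 (1 M in CH2Cl2, excess), C6HMe5, CH2Cl2, −78 → −30 °C; MeOH at −78 °C, then aq. NaHCO3
Reagents that add atoms: none
Why: Lewis-acid debenzylation: BCl3 ionises the benzyl–oxygen bonds and pentamethylbenzene traps the benzyl cations before they can alkylate the stilbene or the resorcinol ring. Aryl methyl ethers are inert at this temperature, and the alkene, which hydrogenolysis would reduce, is untouched.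

## Compound list

1 | benzyloxyacetyl chloride | O=C(Cl)COCc1ccccc1 | starting material
2 | 2-(benzyloxy)-N-methoxy-N-methylacetamide | CON(C)C(=O)COCc1ccccc1 | intermediate
3 | ethynyltrimethylsilane | C#C[Si](C)(C)C | starting material
4 | lithium (trimethylsilyl)acetylide | [Li]C#C[Si](C)(C)C | intermediate (not isolated)
5 | 1-(benzyloxy)-4-(trimethylsilyl)but-3-yn-2-one | O=C(COCc1ccccc1)C#C[Si](C)(C)C | intermediate
6 | (R)-1-(benzyloxy)-4-(trimethylsilyl)but-3-yn-2-ol | O[C@H](C#C[Si](C)(C)C)COCc1ccccc1 | intermediate
7 | (R)-1-(benzyloxy)-4-(trimethylsilyl)but-3-yn-2-yl methanesulfonate | CS(=O)(=O)O[C@H](C#C[Si](C)(C)C)COCc1ccccc1 | intermediate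
8 | syringaldehyde (4-hydroxy-3,5-dimethoxybenzaldehyde) | COc1cc(C=O)cc(OC)c1O | starting material
9 | 4-(benzyloxy)-3,5-dimethoxybenzaldehyde | COc1cc(C=O)cc(OC)c1OCc1ccccc1 | intermediate
10 | ethyl[(aR)-4-(benzyloxy)-1-(trimethylsilyl)buta-1,2-dien-1-yl]zinc | CC[Zn]C([Si](C)(C)C)=[C@]=C([H])COCc1ccccc1 | intermediate (not isolated)
11 | (1R,2S)-1-[4-(benzyloxy)-3,5-dimethoxyphenyl]-2-[(benzyloxy)methyl]-4-(trimethylsilyl)but-3-yn-1-ol | COc1cc([C@@H]([C@@H](C#C[Si](C)(C)C)COCc2ccccc2)O)cc(OC)c1OCc1ccccc1 | intermediate
12 | trichloroethylene | ClC=C(Cl)Cl | starting material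
13 | (E)-1,2-dichlorovinyl ether of 11 | COc1cc([C@@H]([C@@H](C#C[Si](C)(C)C)COCc2ccccc2)O/C(Cl)=C\Cl)cc(OC)c1OCc1ccccc1 | intermediate (not isolated)
14 | lithium alkynyl ether (2-lithioethynyl ether of 11) | COc1cc([C@@H]([C@@H](C#C[Si](C)(C)C)COCc2ccccc2)OC#C[Li])cc(OC)c1OCc1ccccc1 | intermediate (not isolated)
15 | triethyl({[(1R,2S)-1-[4-(benzyloxy)-3,5-dimethoxyphenyl]-2-[(benzyloxy)methyl]-4-(trimethylsilyl)but-3-yn-1-yl]oxy}ethynyl)silane | COc1cc([C@@H]([C@@H](C#C[Si](C)(C)C)COCc2ccccc2)OC#C[Si](CC)(CC)CC)cc(OC)c1OCc1ccccc1 | intermediate
16 | triethyl({[(1R,2S)-1-[4-(benzyloxy)-3,5-dimethoxyphenyl]-2-[(benzyloxy)methyl]but-3-yn-1-yl]oxy}ethynyl)silane | COc1cc([C@@H]([C@@H](C#C)COCc2ccccc2)OC#C[Si](CC)(CC)CC)cc(OC)c1OCc1ccccc1 | intermediate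
17 | 3,3-diethoxyprop-1-yne | C#CC(OCC)OCC | starting material
18 | (2R,3S)-2-[4-(benzyloxy)-3,5-dimethoxyphenyl]-3-[(benzyloxy)methyl]-5-(diethoxymethyl)-7-(triethylsilyl)-2,3-dihydrobenzofuran | COc1cc([C@@H]2Oc3c([Si](CC)(CC)CC)cc(C(OCC)OCC)cc3[C@H]2COCc2ccccc2)cc(OC)c1OCc1ccccc1 | intermediate
19 | (2R,3S)-2-[4-(benzyloxy)-3,5-dimethoxyphenyl]-3-[(benzyloxy)methyl]-5-(diethoxymethyl)-7-iodo-2,3-dihydrobenzofuran | COc1cc([C@@H]2Oc3c(I)cc(C(OCC)OCC)cc3[C@H]2COCc2ccccc2)cc(OC)c1OCc1ccccc1 | intermediate
20 | (2R,3S)-2-[4-(benzyloxy)-3,5-dimethoxyphenyl]-3-[(benzyloxy)methyl]-5-(diethoxymethyl)-7-methoxy-2,3-dihydrobenzofuran | COc1cc([C@@H]2Oc3c(OC)cc(C(OCC)OCC)cc3[C@H]2COCc2ccccc2)cc(OC)c1OCc1ccccc1 | intermediate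
21 | (2R,3S)-2-[4-(benzyloxy)-3,5-dimethoxyphenyl]-3-[(benzyloxy)methyl]-7-methoxy-2,3-dihydrobenzofuran-5-carbaldehyde | COc1cc([C@@H]2Oc3c(OC)cc(C=O)cc3[C@H]2COCc2ccccc2)cc(OC)c1OCc1ccccc1 | intermediate
22 | 3,5-bis(benzyloxy)benzyl bromide | BrCc1cc(OCc2ccccc2)cc(OCc2ccccc2)c1 | starting material
23 | diethyl [3,5-bis(benzyloxy)benzyl]phosphonate | CCOP(=O)(Cc1cc(OCc2ccccc2)cc(OCc2ccccc2)c1)OCC | intermediate
24 | potassium salt of the benzylic carbanion of 23 | [K+].CCOP(=O)([CH-]c1cc(OCc2ccccc2)cc(OCc2ccccc2)c1)OCC | intermediate (not isolated)
25 | (2R,3S)-2-[4-(benzyloxy)-3,5-dimethoxyphenyl]-3-[(benzyloxy)methyl]-5-{(E)-2-[3,5-bis(benzyloxy)phenyl]ethenyl}-7-methoxy-2,3-dihydrobenzofuran | COc1cc([C@@H]2Oc3c(OC)cc(/C=C/c4cc(OCc5ccccc5)cc(OCc5ccccc5)c4)cc3[C@H]2COCc2ccccc2)cc(OC)c1OCc1ccccc1 | intermediate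
26 | Gnetucleistol F | COc1cc([C@@H]2Oc3c(OC)cc(/C=C/c4cc(O)cc(O)c4)cc3[C@H]2CO)cc(OC)c1O | target

## Step count and least certain steps

Total: 15 steps. Longest linear sequence: 13 steps (steps 1 to 4, 6 to 12, 14 and 15, from 1 to 26).

**Step 9 (key step).** Three things may go wrong.
- Alkyne 17 may insert in the reverse orientation, putting the acetal-bearing carbon next to the silylated carbon. Rhodium catalysts can favour this when the steric bias is small.
- Oxidative cyclisation of the hindered silyl ynol ether may be slow, so that 17 trimerises with itself.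
- The cationic metal may cause hydration or ionisation of the benzylic ynol ether.

Fallback: the third alkyne is made intramolecular through a temporary silicon tether, so that connectivity and not sterics fixes the orientation. It sets out from 16. The terminal alkyne is lithiated (n-BuLi, THF, −78 °C) and quenched with dichlorodiisopropylsilane, then with propargyl alcohol and imidazole, to give the silicon-tethered triyne F1. The same rhodium catalyst, or RhCl(PPh3)3, should cyclise it to the tricyclic benzoxasilole F2, in which C4 carries the tether silicon and C5 the tether CH2O group. TBAF in THF cleaves the Si–O bond and protodesilylates C4, while the unactivated triethylsilyl group at C7 stays, giving the 5-hydroxymethyl compound F3. MnO2 oxidation gives the 5-carbaldehyde F4. Acetalisation with triethyl orthoformate (EtOH, PPTS) comes back to the route at 18.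

**Step 8.** The selectivity between the two alkynyl C–Si bonds may be lost, because the alkoxyacetylide could be a better leaving group than expected; the triethylsilyl cap would then be removed as well. Fallback: the cap on the ynol ether is changed to triethylgermyl, whose bond to an alkyne carbon resists carbonate in methanol. It sets out from 11. Step 7 is repeated with chlorotriethylgermane as the quench, giving the germyl ynol ether F5. K2CO3 in methanol then removes only the trimethylsilyl group, giving the germyl diyne F6. Cycloaddition with 17 under the conditions of step 9 gives the 7-triethylgermyl dihydrobenzofuran F7. N-Iodosuccinimide in acetonitrile at rt converts the aryl germane into iodide 19, where the route is rejoined.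

**Step 7.** The potassium alkoxide may react in other ways before it is trapped: transfer of the alkynyl trimethylsilyl group to oxygen, or fragmentation of the homopropargylic alkoxide back to 9. The product may also be lost on isolation by acid-catalysed hydration or by rearrangement on warming. Fallback: the ynol ether is built without an alkoxide, by way of a formate. It sets out from 11. Formylation (acetic formic anhydride, pyridine) gives the formate F8. Ramirez dibromo-olefination (CBr4, PPh3, CH2Cl2, 0 °C) gives the 2,2-dibromovinyl ether F9. n-BuLi (2.2 equiv, THF, −78 °C) converts it, by bromine–lithium exchange, Fritsch–Buttenberg–Wiechell rearrangement and deprotonation, into the same lithium alkynyl ether 14, and chlorotriethylsilane then gives 15.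

**Step 10.** The iodine electrophile may also attack a C–H position of the syringyl ring, since ipso-substitution of a triethylsilyl group is slower than that of a trimethylsilyl group, or traces of acid may open the acetal. Fallback: the electrophilic substitution is moved from silicon to germanium. The germyl series described for step 8 is used, in which N-iodosuccinimide cleaves the aryl–germanium bond under conditions too mild for C–H iodination. It sets out from 11, comes back at 19 and makes no compound beyond F5 to F7.

**Step 15.** The Lewis acid may ionise the C2–O1 benzylic ether (ring opening, epimerisation or trapping of the cation). The electron-rich stilbene may oligomerise during the slower cleavage of the primary alkyl benzyl ether, or the debenzylation may stay incomplete. Fallback: the benzyl ethers of the chiral half are removed by hydrogenolysis before any alkene exists, and the stilbene is then made by a Heck reaction that tolerates free hydroxyl groups. It sets out from 20. H2 over palladium on carbon (Pd/C) in EtOAc, stopped after uptake of two equivalents, gives the phenol alcohol F10. PPTS in wet acetone gives the hydroxy aldehyde F11. Wittig methylenation (Ph3P=CH2 in excess, THF) gives the styrene F12. Heck coupling with 5-iodoresorcinol (Pd(OAc)2, P(o-tol)3, Et3N, DMF, 80 °C) then gives 26 directly.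

## Further compounds

F1 | step 9 | diisopropyl(prop-2-yn-1-yloxy)silyl derivative of 16 at the carbon-bound alkyne (silicon-tethered triyne) | COc1cc([C@@H]([C@@H](C#C[Si](C(C)C)(C(C)C)OCC#C)COCc2ccccc2)OC#C[Si](CC)(CC)CC)cc(OC)c1OCc1ccccc1
F2 | step 9 | tricyclic benzoxasilole: dihydrobenzofuran with C4–Si(iPr)2–O–CH2–C5 bridge and 7-triethylsilyl group | COc1cc([C@@H]2Oc3c([Si](CC)(CC)CC)cc4CO[Si](C(C)C)(C(C)C)c4c3[C@H]2COCc2ccccc2)cc(OC)c1OCc1ccccc1
F3 | step 9 | [(2R,3S)-2-[4-(benzyloxy)-3,5-dimethoxyphenyl]-3-[(benzyloxy)methyl]-7-(triethylsilyl)-2,3-dihydrobenzofuran-5-yl]methanol | COc1cc([C@@H]2Oc3c([Si](CC)(CC)CC)cc(CO)cc3[C@H]2COCc2ccccc2)cc(OC)c1OCc1ccccc1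
F4 | step 9 | (2R,3S)-2-[4-(benzyloxy)-3,5-dimethoxyphenyl]-3-[(benzyloxy)methyl]-7-(triethylsilyl)-2,3-dihydrobenzofuran-5-carbaldehyde | COc1cc([C@@H]2Oc3c([Si](CC)(CC)CC)cc(C=O)cc3[C@H]2COCc2ccccc2)cc(OC)c1OCc1ccccc1
F5 | step 8 | triethylgermylethynyl ether of 11 | COc1cc([C@@H]([C@@H](C#C[Si](C)(C)C)COCc2ccccc2)OC#C[Ge](CC)(CC)CC)cc(OC)c1OCc1ccccc1
F6 | step 8 | triethylgermylethynyl ether with free carbon-bound alkyne (germyl diyne) | COc1cc([C@@H]([C@@H](C#C)COCc2ccccc2)OC#C[Ge](CC)(CC)CC)cc(OC)c1OCc1ccccc1
F7 | step 8 | (2R,3S)-2-[4-(benzyloxy)-3,5-dimethoxyphenyl]-3-[(benzyloxy)methyl]-5-(diethoxymethyl)-7-(triethylgermyl)-2,3-dihydrobenzofuran | COc1cc([C@@H]2Oc3c([Ge](CC)(CC)CC)cc(C(OCC)OCC)cc3[C@H]2COCc2ccccc2)cc(OC)c1OCc1ccccc1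
F8 | step 7 | formate ester of 11 | COc1cc([C@@H]([C@@H](C#C[Si](C)(C)C)COCc2ccccc2)OC=O)cc(OC)c1OCc1ccccc1
F9 | step 7 | 2,2-dibromovinyl ether of 11 | COc1cc([C@@H]([C@@H](C#C[Si](C)(C)C)COCc2ccccc2)OC=C(Br)Br)cc(OC)c1OCc1ccccc1
F0 | step 10 | none | none
F10 | step 15 | 4-[(2R,3S)-5-(diethoxymethyl)-3-(hydroxymethyl)-7-methoxy-2,3-dihydrobenzofuran-2-yl]-2,6-dimethoxyphenol | COc1cc([C@@H]2Oc3c(OC)cc(C(OCC)OCC)cc3[C@H]2CO)cc(OC)c1O
F11 | step 15 | (2R,3S)-2-(4-hydroxy-3,5-dimethoxyphenyl)-3-(hydroxymethyl)-7-methoxy-2,3-dihydrobenzofuran-5-carbaldehyde | COc1cc([C@@H]2Oc3c(OC)cc(C=O)cc3[C@H]2CO)cc(OC)c1O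
F12 | step 15 | 4-[(2R,3S)-5-ethenyl-3-(hydroxymethyl)-7-methoxy-2,3-dihydrobenzofuran-2-yl]-2,6-dimethoxyphenol | COc1cc([C@@H]2Oc3c(OC)cc(C=C)cc3[C@H]2CO)cc(OC)c1O
A1 | alternative 1 | methyl trans-5-bromo-2-(3,5-dimethoxy-4-mesyloxyphenyl)-7-methoxy-2,3-dihydrobenzofuran-3-carboxylate | COc1cc([C@@H]2Oc3c(OC)cc(Br)cc3[C@H]2C(=O)OC)cc(OC)c1OS(C)(=O)=O
A2 | alternative 2 | trans-2-(4-benzyloxy-3,5-dimethoxyphenyl)-3-(benzyloxymethyl)-5-(triisopropylsilyloxy)-2,3-dihydrobenzofuran-7-ol | COc1cc([C@@H]2Oc3c(O)cc(O[Si](C(C)C)(C(C)C)C(C)C)cc3[C@H]2COCc2ccccc2)cc(OC)c1OCc1ccccc1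
A3 | alternative 3 | trans-2-(4-benzyloxy-3,5-dimethoxyphenyl)-5-bromo-3-[(tert-butyldimethylsilyloxy)methyl]-7-methoxy-2,3-dihydrobenzofuran | COc1cc([C@@H]2Oc3c(OC)cc(Br)cc3[C@H]2CO[Si](C)(C)C(C)(C)C)cc(OC)c1OCc1ccccc1
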